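**Retrosynthetic overview**

1. The target is numbered as (4R)-4-hydroxy-2-acylcyclohexane-1,3-dione (C1 = enolic carbon next to C6H2, C3 = carbonyl next to carbinol C4). Hydrolysis (C=N to C=O) and N–O cleavage lead back to benzisoxazolone 17, in which the side-chain carbonyl carbon, C2 and C1 with its oxygen sit in a temporary isoxazole ring.
2. Key disconnection: the C5–C6 bond between the two ring CH2 groups, giving the 4-glycidoyl-5-methylisoxazole 15 (C6 = 5-methyl carbon, C5 = oxirane CH2, C4 = oxirane CH with its oxygen and configuration).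
3. Enabling feature: the enolised β-diketone O=C(side chain)–C2=C1–OH is an isoxazole retron, which turns C6 into a vinylogously acidic 5-methyl group held next to the C3 acyl group. The C1–O/C4–OH 1,4-relationship across C5–C6 is that of a carbanion-opened epoxide.
4. 15 comes from a [3+2] cycloaddition of nitrile oxide 14 (from the C18 dienal oxime 8; diene by Suzuki coupling of 3 and 5) with epoxy ynone 12 (from methyl (R)-glycidate 9).
5. Ring order: oxirane (bought, carries the stereocentre), then isoxazole (step 8, temporary), then carbocycle (step 9, consumes the oxirane), then the isoxazole is opened (steps 10 and 11).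

Key step: step 9

Remark: the drawn enol is taken as one of the rapidly interconverting tautomers of the (4R)-triketone, and oxime 8 is used as its mixture of C=N isomers, both of which give the same nitrile oxide.

**Route**

Step 1
Reactants: 1 dec-1-yne
Product: 3 (E)-1-iododec-1-ene, via alkenylzirconocene chloride 2 (not isolated)
Conditions: Cp2Zr(H)Cl (1.2 equiv), THF, rt; then I2, 0 °C
Reagents that add atoms: iodine, II
Why: Hydrozirconation adds Zr–H syn across the terminal alkyne with zirconium on the terminal carbon, and iodinolysis of the C–Zr bond with retention should give the (E)-iodide (hydrozirconation–iodination).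

Step 2
Reactants: 4 oct-7-yn-1-ol
Product: 5 (E)-8-(4,4,5,5-tetramethyl-1,3,2-dioxaborolan-2-yl)oct-7-en-1-ol
Conditions: B2pin2 (1.1 equiv), CuCl (5 mol%), Xantphos (5 mol%), NaOtBu (10 mol%), MeOH (2 equiv), THF, rt
Reagents that add atoms: bis(pinacolato)diboron, CC1(C)OB(OC1(C)C)B1OC(C)(C)C(C)(C)O1
Why: Copper-catalysed syn borylcupration of the terminal alkyne (boron to the terminal carbon) followed by protonation of the C–Cu bond by MeOH should give the (E)-alkenylboronate and tolerates the free hydroxyl (formal anti-Markovnikov hydroboration).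

Step 3
Reactants: 3 (E)-1-iododec-1-ene; 5 (E)-8-(4,4,5,5-tetramethyl-1,3,2-dioxaborolan-2-yl)oct-7-en-1-ol
Product: 6 (7E,9E)-octadeca-7,9-dien-1-ol
Conditions: Pd(PPh3)4 (5 mol%), aq. KOH (3 equiv), THF, 50 °C
Reagents that add atoms: none
Why: Suzuki–Miyaura alkenyl–alkenyl coupling proceeds with retention at both partners, so the (7E,9E)-diene is fixed by the geometries set in steps 1 and 2.

Step 4
Reactants: 6 (7E,9E)-octadeca-7,9-dien-1-ol
Product: 7 (7E,9E)-octadeca-7,9-dienal
Conditions: Dess–Martin periodinane (1.2 equiv), CH2Cl2, 0 °C to rt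
Reagents that add atoms: none
Why: Dess–Martin oxidation converts the primary alcohol into the aldehyde under near-neutral conditions that leave the conjugated diene untouched.

Step 5
Reactants: 7 (7E,9E)-octadeca-7,9-dienal
Product: 8 (7E,9E)-octadeca-7,9-dienal oxime
Conditions: NH2OH·HCl (1.5 equiv), NaOAc (2 equiv), EtOH/H2O, rt
Reagents that add atoms: hydroxylamine hydrochloride, Cl.NO
Why: Condensation of the aldehyde with hydroxylamine gives the aldoxime (oxime formation), whose C=N geometry does not matter for the next use.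

Step 6
Reactants: 9 methyl (2R)-oxirane-2-carboxylate
Product: 10 (2R)-N-methoxy-N-methyloxirane-2-carboxamide
Conditions: MeNH(OMe)·HCl (1.5 equiv), iPrMgCl (3.0 equiv), THF, −20 °C; then AcOH
Reagents that add atoms: N,O-dimethylhydroxylamine hydrochloride, CNOC.Cl
Why: The chloromagnesium amide formed in the flask should displace methoxide from the ester at low temperature faster than it opens the epoxide (Weinreb amide synthesis by ester aminolysis), and the stereocentre is not involved.

Step 7
Reactants: 10 (2R)-N-methoxy-N-methyloxirane-2-carboxamide; 11 prop-1-yn-1-ylmagnesium bromide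
Product: 12 1-[(2R)-oxiran-2-yl]but-2-yn-1-one
Conditions: THF, −78 °C to −20 °C; then AcOH, −78 °C
Reagents that add atoms: none
Why: Alkynyl Grignard addition to the Weinreb amide stops at the chelated tetrahedral intermediate, which releases the ynone only on the cold acidic quench (Weinreb ketone synthesis), so over-addition and amine addition to the ynone should be avoided.

Step 8
Reactants: 8 (7E,9E)-octadeca-7,9-dienal oxime; 12 1-[(2R)-oxiran-2-yl]but-2-yn-1-one
Product: 15 [3-[(6E,8E)-heptadeca-6,8-dien-1-yl]-5-methyl-1,2-oxazol-4-yl][(2R)-oxiran-2-yl]methanone, via hydroximoyl chloride 13 (not isolated), via nitrile oxide 14 (not isolated)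
Conditions: NCS (1.05 equiv), DMF, rt; then 12 (1.3 equiv), KHCO3 (3 equiv), EtOAc, rt
Reagents that add atoms: none
Why: Slow dehydrochlorination releases the nitrile oxide, whose 1,3-dipolar (Huisgen) cycloaddition to the electron-poor alkyne should place the dipole oxygen on the methyl-bearing β-carbon and the acyl group at C4 of the isoxazole; the 1,2-disubstituted diene is a much poorer dipolarophile and the epoxide stereocentre is untouched.

Step 9
Reactants: 15 [3-[(6E,8E)-heptadeca-6,8-dien-1-yl]-5-methyl-1,2-oxazol-4-yl][(2R)-oxiran-2-yl]methanone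
Product: 17 (5R)-3-[(6E,8E)-heptadeca-6,8-dien-1-yl]-5-hydroxy-6,7-dihydro-1,2-benzoxazol-4(5H)-one, via lithiated isoxazole 16 (not isolated)
Conditions: LiN(SiMe3)2 (1.1 equiv), THF, −78 °C to 0 °C; then AcOH, −78 °C
Reagents that add atoms: none
Why: Proposed new method: the amide base should remove a proton only from the 5-methyl group, whose carbanion is a vinylogous enolate of the 4-acyl group, and this carbanion attacks the oxirane CH2 in an intramolecular SN2 opening that forms the C6–C7 bond of 17 (C5–C6 of the target) and releases the alkoxide; the closest known reaction types are the Stork epoxynitrile cyclisation and the lateral metalation–alkylation of 5-methylisoxazoles. The carbocycle closes in the 6-(enolendo)-exo-tet mode at the oxirane CH2 (fused, endo mode of epoxide opening), because attack at the oxirane CH would be a 5-(enolendo)-exo-tet closure that Baldwin's enolate rules disfavour and would give a strained 5,5-fused system. No new stereocentre is made: the C–O bond of the oxirane CH is not broken, so the (R) configuration bought with 9 becomes the (5R) carbinol with retention, and before ring closure this carbon cannot epimerise because enolisation would require an alkylidene oxirane. The step needs site-selective deprotonation, regioselective epoxide opening and freedom from O-alkylation, and the isoxazole secures all three: it holds the methyl and acyl groups on adjacent ring carbons, it leaves the α-CH2 of the 3-alkyl chain unconjugated with the carbonyl and therefore far less acidic, and it ties up both diketone oxygens as ring O and N. Lithium coordination to the carbonyl and oxirane oxygens should assist the opening, and the cold AcOH quench protonates the ketol alkoxide before base can act on the product.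

Step 10
Reactants: 17 (5R)-3-[(6E,8E)-heptadeca-6,8-dien-1-yl]-5-hydroxy-6,7-dihydro-1,2-benzoxazol-4(5H)-one
Product: 18 (4R)-2-[(7E,9E)-1-aminooctadeca-7,9-dien-1-ylidene]-4-hydroxycyclohexane-1,3-dione
Conditions: Mo(CO)6 (1.0 equiv), MeCN/H2O (15:1), 80 °C
Reagents that add atoms: none
Why: Zerovalent molybdenum inserts into the weak N–O bond and water protonates the fragments (Mo(CO)6-mediated reductive cleavage of isoxazoles to β-amino enones), a method that does not reduce C=C bonds or the α-ketol and is the classical way to open 6,7-dihydro-1,2-benzoxazol-4(5H)-ones.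

Step 11
Reactants: 18 (4R)-2-[(7E,9E)-1-aminooctadeca-7,9-dien-1-ylidene]-4-hydroxycyclohexane-1,3-dione
Product: 19 (6R)-3,6-dihydroxy-2-[(7E,9E)-octadeca-7,9-dienoyl]cyclohex-2-en-1-one
Conditions: 1 M aq. HCl/THF (1:3), 45 °C
Reagents that add atoms: water, O
Why: Acid hydrolysis of the vinylogous amide (enaminone hydrolysis) exchanges NH2 for OH and traps ammonia as its salt, giving the enolised β-triketone; the carbinol centre should not epimerise because the adjacent carbonyl is engaged in the chelated enol system.

**Compound list**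

1 | dec-1-yne | C#CCCCCCCCC | starting material
2 | chloro[(E)-dec-1-en-1-yl]bis(cyclopentadienyl)zirconium (rings drawn σ-bonded) | CCCCCCCC/C=C/[Zr](Cl)(C1C=CC=C1)C1C=CC=C1 | intermediate
3 | (E)-1-iododec-1-ene | CCCCCCCC/C=C/I | intermediate
4 | oct-7-yn-1-ol | C#CCCCCCCO | starting material
5 | (E)-8-(4,4,5,5-tetramethyl-1,3,2-dioxaborolan-2-yl)oct-7-en-1-ol | OCCCCCC/C=C/B1OC(C)(C)C(C)(C)O1 | intermediate
6 | (7E,9E)-octadeca-7,9-dien-1-ol | OCCCCCC/C=C/C=C/CCCCCCCC | intermediate
7 | (7E,9E)-octadeca-7,9-dienal | O=CCCCCC/C=C/C=C/CCCCCCCC | intermediate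
8 | (7E,9E)-octadeca-7,9-dienal oxime (mixture of C=N isomers) | ON=CCCCCC/C=C/C=C/CCCCCCCC | intermediate
9 | methyl (2R)-oxirane-2-carboxylate | COC(=O)[C@H]1CO1 | starting material
10 | (2R)-N-methoxy-N-methyloxirane-2-carboxamide | CON(C)C(=O)[C@H]1CO1 | intermediate
11 | prop-1-yn-1-ylmagnesium bromide | CC#C[Mg]Br | starting material
12 | 1-[(2R)-oxiran-2-yl]but-2-yn-1-one | CC#CC(=O)[C@H]1CO1 | intermediate
13 | (7E,9E)-N-hydroxyoctadeca-7,9-dienimidoyl chloride | ON=C(Cl)CCCCC/C=C/C=C/CCCCCCCC | intermediate
14 | (7E,9E)-octadeca-7,9-dienenitrile oxide | [O-][N+]#CCCCCC/C=C/C=C/CCCCCCCC | intermediate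
15 | [3-[(6E,8E)-heptadeca-6,8-dien-1-yl]-5-methyl-1,2-oxazol-4-yl][(2R)-oxiran-2-yl]methanone | CCCCCCCC/C=C/C=C/CCCCCc1noc(C)c1C(=O)[C@H]1CO1 | intermediate
16 | {3-[(6E,8E)-heptadeca-6,8-dien-1-yl]-4-[(2R)-oxirane-2-carbonyl]-1,2-oxazol-5-yl}methyllithium | [Li]Cc1onc(CCCCC/C=C/C=C/CCCCCCCC)c1C(=O)[C@H]1CO1 | intermediate
17 | (5R)-3-[(6E,8E)-heptadeca-6,8-dien-1-yl]-5-hydroxy-6,7-dihydro-1,2-benzoxazol-4(5H)-one | CCCCCCCC/C=C/C=C/CCCCCc1noc2CC[C@@H](O)C(=O)c12 | intermediate
18 | (4R)-2-[(7E,9E)-1-aminooctadeca-7,9-dien-1-ylidene]-4-hydroxycyclohexane-1,3-dione | NC(CCCCC/C=C/C=C/CCCCCCCC)=C1C(=O)CC[C@@H](O)C1=O | intermediate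
19 | (6R)-3,6-dihydroxy-2-[(7E,9E)-octadeca-7,9-dienoyl]cyclohex-2-en-1-one | CCCCCCCC/C=C/C=C/CCCCCC(=O)C1=C(O)CC[C@@H](O)C1=O | target

**Step count and risks**

Total steps: 11. Longest linear sequence: 8 steps (steps 2, 3, 4, 5, 8, 9, 10, 11, from oct-7-yn-1-ol).

Steps most likely to fail:

Step 9. The fused-mode epoxide opening may be slower than intermolecular addition of the lateral carbanion to the ketone of a second molecule, or the carbanion may simply be re-protonated on work-up; base-induced epimerisation of the product ketol is a further danger. The fallback sets out from 15 and returns at 17, using only known reaction types. MgI2 (Et2O/toluene, −40 °C) should open the oxirane at its CH2 to the iodohydrin (2S)-1-{3-[(6E,8E)-heptadeca-6,8-dien-1-yl]-5-methyl-1,2-oxazol-4-yl}-2-hydroxy-3-iodopropan-1-one F1. TBSOTf/2,6-lutidine then gives the silyl ether (2S)-2-[(tert-butyldimethylsilyl)oxy]-1-{3-[(6E,8E)-heptadeca-6,8-dien-1-yl]-5-methyl-1,2-oxazol-4-yl}-3-iodopropan-1-one F2. LiN(SiMe3)2 in THF/DMPU at −78 °C closes the same C–C bond by a 6-(enolendo)-exo-tet alkylation of the lateral carbanion with the primary iodide, giving (5R)-5-[(tert-butyldimethylsilyl)oxy]-3-[(6E,8E)-heptadeca-6,8-dien-1-yl]-6,7-dihydro-1,2-benzoxazol-4(5H)-one F3. HF·pyridine in THF removes the silyl group to give 17.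

Step 8. Dimerisation of the aliphatic nitrile oxide to its furoxan may outrun cycloaddition to the internal ynone, and the dipole oxygen may add in part to the carbonyl-bearing alkyne carbon, lowering regiocontrol. The fallback sets out from 12 (with 8) and returns at 15. PBu3-catalysed addition of MeOH (CH2Cl2, rt) converts 12 into the push–pull alkene (2E)-3-methoxy-1-[(2R)-oxiran-2-yl]but-2-en-1-one F4. Nitrile oxide 14, generated from 8 as in step 8, then adds with its oxygen at the methoxy-bearing carbon to give {3-[(6E,8E)-heptadeca-6,8-dien-1-yl]-5-methoxy-5-methyl-4,5-dihydro-1,2-oxazol-4-yl}[(2R)-oxiran-2-yl]methanone F5. F5 loses methanol on warming or on silica gel to give 15 with the regiochemistry fixed by the enol ether.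

Step 7. Bromide from the Grignard solution may open the carbonyl-activated epoxide, and the liberated N,O-dimethylhydroxylamine may add to the ynone during the quench. The fallback sets out from 11, bypasses steps 6 and 7, and returns at 12. Addition of 11 to acrolein (THF, −78 °C) gives racemic hex-1-en-4-yn-3-ol F6. Sharpless asymmetric epoxidation run as a kinetic resolution (Ti(OiPr)4, L-(+)-DIPT, tBuOOH, 4 Å molecular sieves, CH2Cl2, −20 °C) should give the anti epoxy alcohol (1S)-1-[(2R)-oxiran-2-yl]but-2-yn-1-ol F7, the oxirane carbon being set by the tartrate. Dess–Martin oxidation of F7 gives 12.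

**Further compounds**

F1 | step 9 | (2S)-1-{3-[(6E,8E)-heptadeca-6,8-dien-1-yl]-5-methyl-1,2-oxazol-4-yl}-2-hydroxy-3-iodopropan-1-one | CCCCCCCC/C=C/C=C/CCCCCc1noc(C)c1C(=O)[C@H](O)CI
F2 | step 9 | (2S)-2-[(tert-butyldimethylsilyl)oxy]-1-{3-[(6E,8E)-heptadeca-6,8-dien-1-yl]-5-methyl-1,2-oxazol-4-yl}-3-iodopropan-1-one | CCCCCCCC/C=C/C=C/CCCCCc1noc(C)c1C(=O)[C@H](O[Si](C)(C)C(C)(C)C)CI
F3 | step 9 | (5R)-5-[(tert-butyldimethylsilyl)oxy]-3-[(6E,8E)-heptadeca-6,8-dien-1-yl]-6,7-dihydro-1,2-benzoxazol-4(5H)-one | CCCCCCCC/C=C/C=C/CCCCCc1noc2CC[C@@H](O[Si](C)(C)C(C)(C)C)C(=O)c12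
F4 | step 8 | (2E)-3-methoxy-1-[(2R)-oxiran-2-yl]but-2-en-1-one | CO/C(C)=C/C(=O)[C@H]1CO1
F5 | step 8 | {3-[(6E,8E)-heptadeca-6,8-dien-1-yl]-5-methoxy-5-methyl-4,5-dihydro-1,2-oxazol-4-yl}[(2R)-oxiran-2-yl]methanone (mixture of diastereomers) | COC1(C)ON=C(CCCCC/C=C/C=C/CCCCCCCC)C1C(=O)[C@H]1CO1
F6 | step 7 | rac-hex-1-en-4-yn-3-ol | C=CC(O)C#CC
F7 | step 7 | (1S)-1-[(2R)-oxiran-2-yl]but-2-yn-1-ol | CC#C[C@H](O)[C@H]1CO1
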